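**Plan**

- Retrosynthesis: cut the C3 ester; cut C7–C8 and C4a–C8a together (retro-[4+2]); cut C5–C1' and C5–C6 at a 1,1-dichloroalkene; cut C3–C4 (allylation); trace the C2 methyl back to the CH2O of D-serine.
- Enabling feature: ring C4a–C5–C6–C7–C8–C8a is a cyclohexane with N1 on C8a beside the unsubstituted C8. It is therefore the hydrogenated adduct of an N-vinyl dienophile (C8a=C8) and a diene C4a=C5–C6=C7, which the piperidine atoms N1–C2–C3–C4 already tether.
- Forward: the open chain is built first (Garner's aldehyde, allylation, dichloroalkene, Negishi alkylation with the side-chain zinc reagent, vinylation, N-vinylation). One intramolecular Diels–Alder step then closes the piperidine and the carbocycle together. Hydrogenation, CH2O-to-CH3 conversion, esterification and deprotection follow.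
- Stereochemistry: C2 from D-serine; C3 from reagent-controlled allylboration; C5' from (R)-1,2-epoxypentane; C4a and C8a from the cycloaddition ((Z)-diene gives cis fusion, the fused oxazolidinone sets the face); C5 from hydrogenation on the convex face; the E-enoate from the acid.

Key step: step 12

Remark: the quinoline numbering of the target (N1, C2, C3, C4, C4a, C5–C8, C8a; side chain C1'–C8') is used for all intermediates.

**Route**

Step 1
Reactants: 1 (R)-1,2-epoxypentane
Product: 2 (R)-oct-7-en-4-ol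
Conditions: allylMgBr, CuI (10 mol%), THF, −30 → 0 °C; 1 M HCl
Reagents that add atoms: allylmagnesium bromide, C=CC[Mg]Br
Why: CuI-catalysed SN2 opening of the terminal epoxide by the Grignard reagent at the unsubstituted carbon, so the (R) carbinol centre (the future C5') is carried over untouched from the epoxide.

Step 2
Reactants: 2 (R)-oct-7-en-4-ol
Product: 3 (R)-tert-butyldimethyl(oct-7-en-4-yloxy)silane
Conditions: TBSCl, imidazole, DMF, rt
Reagents that add atoms: tert-butyldimethylsilyl chloride, CC(C)(C)[Si](C)(C)Cl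
Why: Standard silylation of a secondary alcohol; the silyl ether should last until the final acid step.

Step 3
Reactants: 3 (R)-tert-butyldimethyl(oct-7-en-4-yloxy)silane
Product: 5 (R)-tert-butyl[(8-iodooctan-4-yl)oxy]dimethylsilane, via alkylzirconocene chloride 4 (not isolated)
Conditions: Cp2Zr(H)Cl, THF, rt; then I2, 0 °C
Reagents that add atoms: iodine, II
Why: Hydrozirconation places zirconium on the terminal carbon and iodinolysis of the C–Zr bond should give the primary iodide without touching the silyl ether.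

Step 4
Reactants: 6 (R)-Garner's aldehyde, tert-butyl (4R)-4-formyl-2,2-dimethyl-1,3-oxazolidine-3-carboxylate
Product: 8 tert-butyl (4R)-4-[(1R)-1-hydroxybut-3-en-1-yl]-2,2-dimethyl-1,3-oxazolidine-3-carboxylate, via borinate ester 7 (not isolated)
Conditions: (+)-Ipc2B(allyl) (1 M in pentane), Et2O, −78 °C; then NaOH, H2O2, 0 °C → rt
Reagents that add atoms: (+)-B-allyldiisopinocampheylborane (the antipode made from (−)-α-pinene), C=CCB([C@H]1C[C@H]2C[C@@H]([C@@H]1C)C2(C)C)[C@H]1C[C@H]2C[C@@H]([C@@H]1C)C2(C)C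
Why: Brown allylboration through a closed chair-like six-membered transition state, in which this antipode delivers allyl to the Re face of the aldehyde and overrides its modest Felkin preference, so C3 is set syn to nitrogen (the minor anti isomer should be separable).

Step 5
Reactants: 8 tert-butyl (4R)-4-[(1R)-1-hydroxybut-3-en-1-yl]-2,2-dimethyl-1,3-oxazolidine-3-carboxylate
Product: 9 tert-butyl (4R)-4-[(1R)-1-(benzyloxy)but-3-en-1-yl]-2,2-dimethyl-1,3-oxazolidine-3-carboxylate
Conditions: NaH, BnBr, Bu4NI (cat.), THF, 0 °C → rt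
Reagents that add atoms: benzyl bromide, BrCc1ccccc1
Why: Williamson etherification of the secondary alkoxide at 0 °C, where O-alkylation should outrun attack of the alkoxide on the Boc group.

Step 6
Reactants: 9 tert-butyl (4R)-4-[(1R)-1-(benzyloxy)but-3-en-1-yl]-2,2-dimethyl-1,3-oxazolidine-3-carboxylate
Product: 11 tert-butyl (4R)-4-[(1R)-1-(benzyloxy)-3-oxopropyl]-2,2-dimethyl-1,3-oxazolidine-3-carboxylate, via secondary ozonide 10 (not isolated)
Conditions: O3, CH2Cl2, −78 °C (stopped at the end point); then PPh3, −78 °C → rt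
Reagents that add atoms: ozone, O=[O+][O-]
Why: Ozonolysis of the only alkene followed by reductive work-up gives the aldehyde carbon that becomes C4a, and the fully substituted nitrogen prevents hemiaminal formation with this aldehyde.

Step 7
Reactants: 11 tert-butyl (4R)-4-[(1R)-1-(benzyloxy)-3-oxopropyl]-2,2-dimethyl-1,3-oxazolidine-3-carboxylate
Product: 12 tert-butyl (4R)-4-[(1R)-1-(benzyloxy)-4,4-dichlorobut-3-en-1-yl]-2,2-dimethyl-1,3-oxazolidine-3-carboxylate
Conditions: PPh3, BrCCl3, MeCN, 0 °C → rt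
Reagents that add atoms: bromotrichloromethane, ClC(Cl)(Cl)Br
Why: Wittig-type dichloromethylenation with the ylide formed from PPh3 and BrCCl3 under neutral conditions, which should avoid β-elimination of the benzyloxy group.

Step 8
Reactants: 12 tert-butyl (4R)-4-[(1R)-1-(benzyloxy)-4,4-dichlorobut-3-en-1-yl]-2,2-dimethyl-1,3-oxazolidine-3-carboxylate
Product: 14 (4R)-4-[(1R)-1-(benzyloxy)-4,4-dichlorobut-3-en-1-yl]-1,3-oxazolidin-2-one, via N-Boc amino alcohol 13 (not isolated)
Conditions: p-TsOH·H2O (cat.), MeOH, rt; evaporate; then NaH, THF, 0 °C → rt; AcOH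
Reagents that add atoms: none
Why: Mild acid methanolysis removes only the N,O-acetonide and the primary alkoxide then attacks the Boc carbonyl with loss of tert-butoxide (5-exo-trig acyl transfer), the released tert-butoxide being consumed at once by the N–H of the product so that the dichloroalkene is not exposed to strong base.

Step 9
Reactants: 5 (R)-tert-butyl[(8-iodooctan-4-yl)oxy]dimethylsilane and 14 (4R)-4-[(1R)-1-(benzyloxy)-4,4-dichlorobut-3-en-1-yl]-1,3-oxazolidin-2-one
Product: 16 (4R)-4-[(1R,3Z,9R)-1-(benzyloxy)-9-[(tert-butyldimethylsilyl)oxy]-4-chlorododec-3-en-1-yl]-1,3-oxazolidin-2-one, via alkylzinc iodide 15 (not isolated)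
Conditions: 5, Zn dust (activated), LiCl, THF, 40 °C; then 14, Pd(DPEphos)Cl2 (5 mol%), THF, rt → 40 °C
Reagents that add atoms: none
Why: Trans-selective Negishi monoalkylation of a 1,1-dichloroalkene, in which zerovalent palladium inserts into the less hindered C–Cl bond trans to C4 and the wide-bite-angle ligand suppresses a second substitution, so the side chain enters trans to C4 and the remaining chlorine is cis to C4.

Step 10
Reactants: 16 (4R)-4-[(1R,3Z,9R)-1-(benzyloxy)-9-[(tert-butyldimethylsilyl)oxy]-4-chlorododec-3-en-1-yl]-1,3-oxazolidin-2-one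
Product: 17 (4R)-4-[(1R,3Z,9R)-1-(benzyloxy)-9-[(tert-butyldimethylsilyl)oxy]-4-ethenyldodec-3-en-1-yl]-1,3-oxazolidin-2-one
Conditions: vinylB(pin), Pd(OAc)2 (5 mol%), SPhos (10 mol%), K3PO4, THF/H2O, 60 °C
Reagents that add atoms: vinylboronic acid pinacol ester, C=CB1OC(C)(C)C(C)(C)O1
Why: Suzuki–Miyaura coupling of the alkenyl chloride with retention of configuration, which puts the vinyl group (C6=C7) cis to C4 and so gives the (Z)-diene with C4 on the inside position.

Step 11
Reactants: 17 (4R)-4-[(1R,3Z,9R)-1-(benzyloxy)-9-[(tert-butyldimethylsilyl)oxy]-4-ethenyldodec-3-en-1-yl]-1,3-oxazolidin-2-one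
Product: 18 (4R)-4-[(1R,3Z,9R)-1-(benzyloxy)-9-[(tert-butyldimethylsilyl)oxy]-4-ethenyldodec-3-en-1-yl]-3-ethenyl-1,3-oxazolidin-2-one
Conditions: vinyl bromide (1 M in THF), CuI (10 mol%), MeNHCH2CH2NHMe (20 mol%), K2CO3, toluene, 90 °C, sealed tube
Reagents that add atoms: vinyl bromide, C=CBr
Why: CuI-catalysed Goldberg-type N-vinylation of the oxazolidinone N–H, an established way to N-vinyl cyclic carbamates, at a temperature where neither cycloaddition nor hydrogen shift of the diene should be fast.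

Step 12
Reactants: 18 (4R)-4-[(1R,3Z,9R)-1-(benzyloxy)-9-[(tert-butyldimethylsilyl)oxy]-4-ethenyldodec-3-en-1-yl]-3-ethenyl-1,3-oxazolidin-2-one
Product: 19 (2R,3R,4aS,8aR)-3-(benzyloxy)-5-[(5R)-5-[(tert-butyldimethylsilyl)oxy]octyl]-1,2,3,4,4a,7,8,8a-octahydroquinoline in which N1 and the 2-CH2O group are closed as the cyclic carbamate (1,2-fused oxazolidin-2-one; C5=C6 double bond)
Conditions: CH2Cl2 (0.02 M), BHT (cat.), 13 kbar, 80 °C
Reagents that add atoms: none
Why: Concerted suprafacial [4+2] cycloaddition of the N-vinyl group C8a=C8 of the oxazolidinone (2π) across the diene C4a=C5–C6=C7 (4π); the closest known reaction type is the intramolecular Diels–Alder reaction of enamides used to build hydroindoles and hydroquinolines, run here under pressure because the cycloaddition has a strongly negative activation volume while the competing [1,5]-hydrogen shift of the (Z)-diene (C4–H to C7) has not, so that 80 °C should suffice. The piperidine ring closes by the bond C4a–C8a over the four-atom tether N1–C2–C3–C4 (type 1, fused mode, chair-like six-membered tether ring) and the cyclohexene ring closes by the bond C7–C8 as the new six-membered [4+2] ring. C4a relative to C8a: C4 stands on the inside position of the (Z)-diene, so the tether can only be spanned with nitrogen exo, and this geometry can give only the cis ring fusion. C4a and C8a relative to C2 and C3: the fused oxazolidinone holds the C2–CH2O bond in the carbamate plane (equatorial on the forming chair), the (Z)-diene needs the vinyl terminus C8 in the axial-type position, and a chair tether then puts C8 trans to the C2 substituent, C3–OBn axial and C5 equatorial, which is the target array at C2, C3, C4a and C8a. The step needs periselectivity over the hydrogen shift and over intermolecular cycloaddition, secured by pressure, moderate temperature and dilution, and facial selectivity, secured by the ring-fused carbamate, which removes the preference of an open-chain N-acyl group for an axial C2 substituent (that preference would lead to the 2,8a-cis series).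

Step 13
Reactants: 19 the tricyclic cycloadduct
Product: 20 (2R,3R,4aS,5S,8aR)-5-[(5R)-5-[(tert-butyldimethylsilyl)oxy]octyl]decahydroquinolin-3-ol in which N1 and the 2-CH2O group are closed as the cyclic carbamate (1,2-fused oxazolidin-2-one)
Conditions: H2 (3 atm), Pd(OH)2/C, EtOAc, rt
Reagents that add atoms: none
Why: Heterogeneous hydrogenation should add hydrogen to C5=C6 from the convex face, anti to the pseudoaxial C4 on the allylic carbon C4a, which sets C5 with H5 cis to H4a and H8a, and the same catalyst hydrogenolyses the benzyl ether.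

Step 14
Reactants: 20 the saturated tricyclic alcohol
Product: 22 (2S,3R,4aS,5S,8aR)-5-[(5R)-5-[(tert-butyldimethylsilyl)oxy]octyl]-2-[(phenylselanyl)methyl]decahydroquinolin-3-ol (same geometry at C2; the descriptor changes because of selenium), via sodium carbamate 21 (not isolated)
Conditions: (PhSe)2, NaBH4, EtOH, rt; then 20, DMF, 110 °C; aqueous work-up
Reagents that add atoms: diphenyl diselenide, c1ccc(cc1)[Se][Se]c1ccccc1
Why: Sodium benzeneselenolate opens the oxazolidinone by SN2 attack at the primary CH2–O carbon (the decarboxylative ring opening known for 2-oxazolidinones with chalcogenolates) and the carbamate salt loses CO2 on aqueous work-up.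

Step 15
Reactants: 22 the amino selenide
Product: 23 (2R,3R,4aS,5S,8aR)-5-[(5R)-5-[(tert-butyldimethylsilyl)oxy]octyl]-2-methyldecahydroquinolin-3-ol
Conditions: Bu3SnH (0.5 M), AIBN (cat.), toluene, 90 °C
Reagents that add atoms: none
Why: Radical chain reduction of the primary alkyl phenyl selenide turns the serine CH2 into the C2 methyl group, the high stannane concentration serving to outrun intramolecular hydrogen transfer.

Step 16
Reactants: 23 the 2-methyl amino alcohol
Product: 24 tert-butyl (2R,3R,4aS,5S,8aR)-5-[(5R)-5-[(tert-butyldimethylsilyl)oxy]octyl]-3-hydroxy-2-methyloctahydroquinoline-1(2H)-carboxylate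
Conditions: Boc2O, i-Pr2NEt, THF, 60 °C
Reagents that add atoms: di-tert-butyl dicarbonate, CC(C)(C)OC(=O)OC(=O)OC(C)(C)C
Why: Carbamate protection of the hindered secondary amine so that only the C3 hydroxyl is acylated next, the hydroxyl itself not reacting with Boc2O in the absence of an acyl-transfer catalyst.

Step 17
Reactants: 24 the N-Boc alcohol and 25 (E)-oct-2-enoic acid
Product: 26 tert-butyl (2R,3R,4aS,5S,8aR)-5-[(5R)-5-[(tert-butyldimethylsilyl)oxy]octyl]-2-methyl-3-[(2E)-oct-2-enoyloxy]octahydroquinoline-1(2H)-carboxylate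
Conditions: DCC, DMAP (cat.), CH2Cl2, 0 °C → rt
Reagents that add atoms: none
Why: Steglich esterification of the axial C3 alcohol, the E geometry of the enoate being that of the acid.

Step 18
Reactants: 26 the protected ester
Product: 27 (2R,3R,4aS,5S,8aR)-5-[(5R)-5-hydroxyoctyl]-2-methyldecahydroquinolin-3-yl (2E)-oct-2-enoate (target)
Conditions: TFA/CH2Cl2/H2O (10:10:1), 0 °C → rt; cold aq. NaHCO3
Reagents that add atoms: none
Why: Aqueous trifluoroacetic acid should cleave the Boc carbamate and the secondary silyl ether in one operation while the ammonium form of the amine prevents O-to-N acyl transfer, and cold bicarbonate work-up frees the base.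

**Compound list**

1 | (R)-1,2-epoxypentane | CCC[C@@H]1CO1 | starting material
2 | (R)-oct-7-en-4-ol | CCC[C@@H](O)CCC=C | intermediate
3 | (R)-tert-butyldimethyl(oct-7-en-4-yloxy)silane | CCC[C@@H](O[Si](C)(C)C(C)(C)C)CCC=C | intermediate
4 | {(5R)-5-[(tert-butyldimethylsilyl)oxy]octyl}zirconocene chloride (not isolated) | CCC[C@@H](O[Si](C)(C)C(C)(C)C)CCCC[Zr](Cl)(C1C=CC=C1)C1C=CC=C1 | intermediate
5 | (R)-tert-butyl[(8-iodooctan-4-yl)oxy]dimethylsilane | CCC[C@@H](O[Si](C)(C)C(C)(C)C)CCCCI | intermediate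
6 | (R)-Garner's aldehyde, tert-butyl (4R)-4-formyl-2,2-dimethyl-1,3-oxazolidine-3-carboxylate | CC(C)(C)OC(=O)N1[C@@H](C=O)COC1(C)C | starting material
7 | O-diisopinocampheylboryl (borinate) ester of 8 (not isolated) | CC(C)(C)OC(=O)N1[C@@H]([C@H](OB([C@H]2C[C@H]3C[C@@H]([C@@H]2C)C3(C)C)[C@H]2C[C@H]3C[C@@H]([C@@H]2C)C3(C)C)CC=C)COC1(C)C | intermediate
8 | tert-butyl (4R)-4-[(1R)-1-hydroxybut-3-en-1-yl]-2,2-dimethyl-1,3-oxazolidine-3-carboxylate | CC(C)(C)OC(=O)N1[C@@H]([C@H](O)CC=C)COC1(C)C | intermediate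
9 | tert-butyl (4R)-4-[(1R)-1-(benzyloxy)but-3-en-1-yl]-2,2-dimethyl-1,3-oxazolidine-3-carboxylate | CC(C)(C)OC(=O)N1[C@@H]([C@H](OCc2ccccc2)CC=C)COC1(C)C | intermediate
10 | secondary ozonide (1,2,4-trioxolane) of 9 (not isolated) | CC(C)(C)OC(=O)N1[C@@H]([C@H](OCc2ccccc2)CC2OCOO2)COC1(C)C | intermediate
11 | tert-butyl (4R)-4-[(1R)-1-(benzyloxy)-3-oxopropyl]-2,2-dimethyl-1,3-oxazolidine-3-carboxylate | CC(C)(C)OC(=O)N1[C@@H]([C@H](OCc2ccccc2)CC=O)COC1(C)C | intermediate
12 | tert-butyl (4R)-4-[(1R)-1-(benzyloxy)-4,4-dichlorobut-3-en-1-yl]-2,2-dimethyl-1,3-oxazolidine-3-carboxylate | CC(C)(C)OC(=O)N1[C@@H]([C@H](OCc2ccccc2)CC=C(Cl)Cl)COC1(C)C | intermediate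
13 | tert-butyl N-[(2R,3R)-3-(benzyloxy)-6,6-dichloro-1-hydroxyhex-5-en-2-yl]carbamate (not isolated) | CC(C)(C)OC(=O)N[C@H](CO)[C@H](OCc1ccccc1)CC=C(Cl)Cl | intermediate
14 | (4R)-4-[(1R)-1-(benzyloxy)-4,4-dichlorobut-3-en-1-yl]-1,3-oxazolidin-2-one | O=C1N[C@@H]([C@H](OCc2ccccc2)CC=C(Cl)Cl)CO1 | intermediate
15 | {(5R)-5-[(tert-butyldimethylsilyl)oxy]octyl}zinc iodide (not isolated) | CCC[C@@H](O[Si](C)(C)C(C)(C)C)CCCC[Zn]I | intermediate
16 | (4R)-4-[(1R,3Z,9R)-1-(benzyloxy)-9-[(tert-butyldimethylsilyl)oxy]-4-chlorododec-3-en-1-yl]-1,3-oxazolidin-2-one | O=C1N[C@@H]([C@H](OCc2ccccc2)C/C=C(\Cl)CCCC[C@H](O[Si](C)(C)C(C)(C)C)CCC)CO1 | intermediate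
17 | (4R)-4-[(1R,3Z,9R)-1-(benzyloxy)-9-[(tert-butyldimethylsilyl)oxy]-4-ethenyldodec-3-en-1-yl]-1,3-oxazolidin-2-one | O=C1N[C@@H]([C@H](OCc2ccccc2)C/C=C(\C=C)CCCC[C@H](O[Si](C)(C)C(C)(C)C)CCC)CO1 | intermediate
18 | (4R)-4-[(1R,3Z,9R)-1-(benzyloxy)-9-[(tert-butyldimethylsilyl)oxy]-4-ethenyldodec-3-en-1-yl]-3-ethenyl-1,3-oxazolidin-2-one | O=C1N(C=C)[C@@H]([C@H](OCc2ccccc2)C/C=C(\C=C)CCCC[C@H](O[Si](C)(C)C(C)(C)C)CCC)CO1 | intermediate
19 | (2R,3R,4aS,8aR)-3-(benzyloxy)-5-[(5R)-5-[(tert-butyldimethylsilyl)oxy]octyl]-1,2,3,4,4a,7,8,8a-octahydroquinoline with N1 and 2-CH2O closed as cyclic carbamate | c1ccc(cc1)CO[C@@H]1C[C@H]2C(CCCC[C@H](O[Si](C)(C)C(C)(C)C)CCC)=CCC[C@H]2N3[C@@H]1COC3=O | intermediate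
20 | (2R,3R,4aS,5S,8aR)-5-[(5R)-5-[(tert-butyldimethylsilyl)oxy]octyl]decahydroquinolin-3-ol with N1 and 2-CH2O closed as cyclic carbamate | O[C@@H]1C[C@H]2[C@@H](CCCC[C@H](O[Si](C)(C)C(C)(C)C)CCC)CCC[C@H]2N3[C@@H]1COC3=O | intermediate
21 | sodium N-carboxylate of 22 (not isolated) | O[C@@H]1C[C@H]2[C@@H](CCCC[C@H](O[Si](C)(C)C(C)(C)C)CCC)CCC[C@H]2N(C(=O)[O-])[C@@H]1C[Se]c1ccccc1.[Na+] | intermediate
22 | (2S,3R,4aS,5S,8aR)-5-[(5R)-5-[(tert-butyldimethylsilyl)oxy]octyl]-2-[(phenylselanyl)methyl]decahydroquinolin-3-ol | O[C@@H]1C[C@H]2[C@@H](CCCC[C@H](O[Si](C)(C)C(C)(C)C)CCC)CCC[C@H]2N[C@@H]1C[Se]c1ccccc1 | intermediate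
23 | (2R,3R,4aS,5S,8aR)-5-[(5R)-5-[(tert-butyldimethylsilyl)oxy]octyl]-2-methyldecahydroquinolin-3-ol | O[C@@H]1C[C@H]2[C@@H](CCCC[C@H](O[Si](C)(C)C(C)(C)C)CCC)CCC[C@H]2N[C@@H]1C | intermediate
24 | tert-butyl (2R,3R,4aS,5S,8aR)-5-[(5R)-5-[(tert-butyldimethylsilyl)oxy]octyl]-3-hydroxy-2-methyloctahydroquinoline-1(2H)-carboxylate | O[C@@H]1C[C@H]2[C@@H](CCCC[C@H](O[Si](C)(C)C(C)(C)C)CCC)CCC[C@H]2N(C(=O)OC(C)(C)C)[C@@H]1C | intermediate
25 | (E)-oct-2-enoic acid | CCCCC/C=C/C(=O)O | starting material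
26 | tert-butyl (2R,3R,4aS,5S,8aR)-5-[(5R)-5-[(tert-butyldimethylsilyl)oxy]octyl]-2-methyl-3-[(2E)-oct-2-enoyloxy]octahydroquinoline-1(2H)-carboxylate | CCCCC/C=C/C(=O)O[C@@H]1C[C@H]2[C@@H](CCCC[C@H](O[Si](C)(C)C(C)(C)C)CCC)CCC[C@H]2N(C(=O)OC(C)(C)C)[C@@H]1C | intermediate
27 | (2R,3R,4aS,5S,8aR)-5-[(5R)-5-hydroxyoctyl]-2-methyldecahydroquinolin-3-yl (2E)-oct-2-enoate | CCCCC/C=C/C(=O)O[C@@H]1C[C@H]2[C@@H](CCCC[C@H](O)CCC)CCC[C@H]2N[C@@H]1C | target

**Step count and risks**

Total: 18 steps. Longest linear sequence: 15 steps (steps 4–18, from 6).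

Steps most likely to fail:

1. Step 12. The (Z)-diene may add too slowly to the unactivated enamide, so that [1,5]-hydrogen shift of the diene, intermolecular cycloaddition or a boat-type closure on the other face could take over. The fallback changes the dienophile to an activated one with a removable group. It sets out from 17: addition–elimination of the oxazolidinone anion (NaH, THF) to (E)-1,2-bis(phenylsulfonyl)ethene should give the N-[(E)-2-(phenylsulfonyl)ethenyl] oxazolidinone F1. Its normal-demand intramolecular Diels–Alder reaction (toluene, BHT, 120 °C, where the hydrogen shift is still slow) should give the 8-(phenylsulfonyl) cycloadduct F2 under the same geometric control. Desulfonylation (Na/Hg, Na2HPO4, MeOH/THF, −20 °C) brings the material back to the route at 19.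

2. Step 9. Trans selectivity may erode, a second substitution at the dichloroalkene may occur, or the zinc reagent may be protonated by the carbamate N–H. The fallback builds the trisubstituted alkene by olefination and sets out from 11 and 5. Alkylation of methyl bis(2,2,2-trifluoroethyl)phosphonoacetate with 5 (NaH, DMF) gives the α-alkyl phosphonate F3. Still–Gennari olefination of 11 (KHMDS, 18-crown-6, THF, −78 °C) should give the (Z)-enoate F4. DIBAL-H reduction gives the (Z)-allylic alcohol F5, MnO2 oxidation gives the (Z)-enal F6, and methylenation with Ph3P=CH2 gives the Garner-protected (Z)-diene F7. Acetonide cleavage (PPTS, MeOH) gives the N-Boc amino alcohol F8, and NaH cyclisation as in step 8 brings it back to the route at 17.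

3. Step 14. The SN2 opening at the β-branched CH2–O carbon may be sluggish, or the silyl ether may be lost in the hot basic medium. The fallback replaces nucleophilic opening by hydrolysis and deoxygenation and sets out from 20. Ba(OH)2 (EtOH/H2O, reflux) cleaves the carbamate to the amino diol F9. Boc2O gives the N-Boc diol F10. Selective iodination of the primary hydroxyl (I2, PPh3, imidazole, 0 °C) gives the N-Boc iodide F11. Reduction with Bu3SnH/AIBN brings it back to the route at 24.

**Further compounds**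

F1 | step 12 | (4R)-4-[(1R,3Z,9R)-1-(benzyloxy)-9-[(tert-butyldimethylsilyl)oxy]-4-ethenyldodec-3-en-1-yl]-3-[(E)-2-(phenylsulfonyl)ethenyl]-1,3-oxazolidin-2-one | O=C1N(/C=C/S(=O)(=O)c2ccccc2)[C@@H]([C@H](OCc2ccccc2)C/C=C(\C=C)CCCC[C@H](O[Si](C)(C)C(C)(C)C)CCC)CO1
F2 | step 12 | 8-(phenylsulfonyl) derivative of 19 (sulfonyl trans to N on the carbocycle) | c1ccc(cc1)CO[C@@H]1C[C@H]2C(CCCC[C@H](O[Si](C)(C)C(C)(C)C)CCC)=CC[C@H](S(=O)(=O)c3ccccc3)[C@H]2N3[C@@H]1COC3=O
F3 | step 9 | methyl (7R)-2-[bis(2,2,2-trifluoroethoxy)phosphoryl]-7-[(tert-butyldimethylsilyl)oxy]decanoate | COC(=O)C(CCCC[C@H](O[Si](C)(C)C(C)(C)C)CCC)P(=O)(OCC(F)(F)F)OCC(F)(F)F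
F4 | step 9 | Garner-protected (Z)-enoate | CC(C)(C)OC(=O)N1[C@@H]([C@H](OCc2ccccc2)C/C=C(\C(=O)OC)CCCC[C@H](O[Si](C)(C)C(C)(C)C)CCC)COC1(C)C
F5 | step 9 | Garner-protected (Z)-allylic alcohol | CC(C)(C)OC(=O)N1[C@@H]([C@H](OCc2ccccc2)C/C=C(\CO)CCCC[C@H](O[Si](C)(C)C(C)(C)C)CCC)COC1(C)C
F6 | step 9 | Garner-protected (Z)-enal | CC(C)(C)OC(=O)N1[C@@H]([C@H](OCc2ccccc2)C/C=C(\C=O)CCCC[C@H](O[Si](C)(C)C(C)(C)C)CCC)COC1(C)C
F7 | step 9 | Garner-protected (Z)-diene | CC(C)(C)OC(=O)N1[C@@H]([C@H](OCc2ccccc2)C/C=C(\C=C)CCCC[C@H](O[Si](C)(C)C(C)(C)C)CCC)COC1(C)C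
F8 | step 9 | N-Boc amino alcohol of the (Z)-diene | CC(C)(C)OC(=O)N[C@H](CO)[C@H](OCc1ccccc1)C/C=C(\C=C)CCCC[C@H](O[Si](C)(C)C(C)(C)C)CCC
F9 | step 14 | (2R,3R,4aS,5S,8aR)-5-[(5R)-5-[(tert-butyldimethylsilyl)oxy]octyl]-2-(hydroxymethyl)decahydroquinolin-3-ol | O[C@@H]1C[C@H]2[C@@H](CCCC[C@H](O[Si](C)(C)C(C)(C)C)CCC)CCC[C@H]2N[C@@H]1CO
F10 | step 14 | N-Boc derivative of F9 | O[C@@H]1C[C@H]2[C@@H](CCCC[C@H](O[Si](C)(C)C(C)(C)C)CCC)CCC[C@H]2N(C(=O)OC(C)(C)C)[C@@H]1CO
F11 | step 14 | N-Boc 2-(iodomethyl) compound | O[C@@H]1C[C@H]2[C@@H](CCCC[C@H](O[Si](C)(C)C(C)(C)C)CCC)CCC[C@H]2N(C(=O)OC(C)(C)C)[C@@H]1CI
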